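**Retrosynthetic overview**
1. Target ⇐ ethyl ester of the cis-5,8-diol ⇐ bicyclic endoperoxide. Key step: one [4+2] addition of singlet O2 to the ring-C 1,3-diene makes both C–O bonds; O–O reduction and saponification follow.
2. Triene ester ⇐ Pd-catalysed α,β-dehydrogenation of the Diels–Alder adduct (a β,γ-unsaturated ester).
3. Rings C and D ⇐ intramolecular Diels–Alder (IMDA) of a (2E,4E)-dienoate tethered to a bicyclo[4.2.0]octadiene; dienoate ⇐ aldehyde + phosphonocrotonate (HWE).
4. Rings A and B ⇐ 6π electrocyclisation of a trans-7,8-disubstituted cyclooctatriene ⇐ Claisen rearrangement of the vinyl ether of a chiral trienol (C–O to C–C chirality relay).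
5. Trienol ⇐ Cu-catalysed enantioselective anti-SN2′ desymmetrisation of meso cyclooctatetraene (COT) oxide with n-OctMgBr ⇐ COT. Ring order: eight-membered ring (bought) → A+B → C+D.

Assumption: the ligand enantiomer in step 2 is the one that gives the (1S,4S)-alcohol (fixed by one Mosher-ester check); tetracycle carbons are labelled C1–C13 in the order of the ring atoms in the target SMILES (C1 octyl-bearing CH, C3=C4, C5 tertiary carbinol, C6 carboxyl carbon, C8 secondary carbinol, C10 CH2), and "convex face" is the face carrying H-13.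

**Step 1**
Reactants: 1 cyclooctatetraene (COT)
Product: 2 cyclooctatetraene monoepoxide (meso cis-9-oxabicyclo[6.1.0]nona-2,4,6-triene)
Conditions: mCPBA (1.0 equiv), NaHCO3, CH2Cl2, 0 °C → rt
Reagents that add atoms: mCPBA (3-chloroperoxybenzoic acid), O=C(OO)c1cccc(Cl)c1
Why: Prilezhaev epoxidation of one of four equivalent cis-alkenes gives the known achiral (meso) monoepoxide, the buffer and one equivalent of peracid limiting bis-epoxidation and acid rearrangement.

**Step 2**
Reactants: 2 cyclooctatetraene monoepoxide, 3 n-octylmagnesium bromide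
Product: 4 (1S,4S,2Z,5Z,7Z)-4-octylcycloocta-2,5,7-trien-1-ol (1,4-trans)
Conditions: CuBr·SMe2 (5 mol %), Taniaphos-type ferrocenyl diphosphine (6 mol %), n-OctMgBr (1.3 equiv, slow addition), CH2Cl2/Et2O, −78 °C; aq NH4Cl
Reagents that add atoms: none
Why: Proposed new method: a chiral L*Cu(I)–octyl cuprate formed by Mg→Cu transmetalation should add anti-SN2′ to one of the two enantiotopic diene termini (C4 vs C7) of meso epoxide 2 (oxidative addition anti to the C–O bond to an allyl-Cu(III), then reductive elimination), so the ligand picks the terminus and sets C1 and C4 together and trans, while slow addition at −78 °C suppresses uncatalysed SN2 opening and MgBr2-induced rearrangement; the closest known reactions are the Cu/phosphoramidite desymmetrisation of this epoxide with dialkylzincs and Cu-catalysed asymmetric SN2′ openings (kinetic resolutions) of cyclic 1,3-diene monoepoxides with Grignard reagents, but a Grignard desymmetrisation of a meso trienyl epoxide has not been shown.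

**Step 3**
Reactants: 4 (1S,4S)-4-octylcycloocta-2,5,7-trien-1-ol, 5 triethylene glycol divinyl ether
Product: 9 2-[(1S,6R,7R,8R)-8-octylbicyclo[4.2.0]octa-2,4-dien-7-yl]acetaldehyde (cis-fused; 7,8-trans; CH2CHO endo; octyl exo), via vinyl ether 6 (not isolated), via cyclooctatriene aldehyde 7 (not isolated), via octyl-endo bicycle 8 (not isolated)
Conditions: Pd(OAc)2 (2 mol %), 1,10-phenanthroline (2.5 mol %), 5 (4 equiv, neat), BHT, 75 °C; then 110 °C; short silica plug to remove Pd and glycol ethers, valence isomers not separated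
Reagents that add atoms: none
Why: Pd(II)-catalysed transfer vinylation forms the allyl vinyl ether C–O bond, the Claisen [3,3] shift through the C1–C2=C3 arm (the one that gives the fully conjugated triene, with octyl on the far face of C3) delivers CH2CHO suprafacially, so cis to the departing oxygen and trans to octyl, and disrotatory 6π electrocyclisation of 7 closes in both senses to the cis-fused bicycles 8 and 9, which interconvert through 7 at this temperature, so 8 is never separated and the equilibrium material, named by its productive component 9, goes on as it is.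

**Step 4**
Reactants: 9 bicyclic aldehyde (the unseparated step-3 material), 10 triethyl 4-phosphonocrotonate
Product: 14 ethyl 1-octyl-tetracyclic 3,7-diene-6-carboxylate (IMDA adduct; H-5 and H-13 cis; CO2Et cis to H-5; rings C/D trans-fused at C9–C13), via endo-dienoate 11 (not isolated), via exo-dienoate 12 (not isolated), via cyclooctatriene dienoate 13 (not isolated)
Conditions: 10, LiHMDS, THF, −78 → 0 °C; solvent switch to PhMe, BHT, 110 °C, 12 h
Reagents that add atoms: none
Why: Vinylogous Horner–Wadsworth–Emmons olefination gives the (2E,4E)-dienoates, the unreactive exo isomer 12 (from the octyl-endo bicycle carried in the step-3 material and from 11 itself on heating) drains through triene 13 by retro-6π/6π into 11, and the intramolecular Diels–Alder reaction of 11 (as in the endiandric acid cascade) adds the side-chain diene across the proximal ring alkene from the tether face, the one-carbon tether allowing only the geometry that sets C5, C6, C9 and C13 as in the target series.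

**Step 5**
Reactants: 14 IMDA adduct
Product: 15 ethyl 1-octyl-tetracyclic 3,5,7-triene-6-carboxylate (C3=C4, C5=C6, C7=C8)
Conditions: LiTMP (1.3 equiv), THF, −40 °C; ZnCl2 (1.4 equiv); [Pd(allyl)Cl]2 (2.5 mol %), allyl pivalate (1.3 equiv), 60 °C
Reagents that add atoms: none
Why: Allyl-palladium-catalysed α,β-dehydrogenation of the zinc ester dienolate works because Pd binds C6 on the convex face, cis to H-5 (ring B shields the other face), so syn β-hydride elimination gives only C5=C6 (H-9 at the other allyl terminus is anti) and the conjugated triene forms without touching C1, C2, C9, C11, C12 or C13.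

**Step 6**
Reactants: 15 triene ester
Product: 17 ethyl ester of the target (cis-5,8-diol), via endoperoxide 16 (not isolated)
Conditions: O2, TPP (1 mol %), white LEDs, CH2Cl2, −20 °C; then thiourea (1.5 equiv), MeOH, 0 °C → rt
Reagents that add atoms: dioxygen, O=O
Why: [4+2] cycloaddition of singlet oxygen to the only s-cis diene (C5=C6–C7=C8; C3=C4–C5=C6 is locked s-trans) should occur from the convex face, away from C12 and the cyclobutane, forming both C–O bonds at once and so setting C5 and C8 cis-1,4, and neutral thiourea reduction of the O–O bond avoids Kornblum–DeLaMare cleavage.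

**Step 7**
Reactants: 17 diol ethyl ester
Product: 18 CNP0106718.3 (target acid)
Conditions: LiOH·H2O (4 equiv), THF/MeOH/H2O, rt → 40 °C; then 1 M HCl to pH 3, 0 °C
Reagents that add atoms: lithium hydroxide, [Li+].[OH-]
Why: Saponification (BAc2) of the ethyl ester is safe because the carboxyl group is trans to C8 across C6=C7 (no lactonisation) and no stereocentre is epimerisable.

**Compound list**
1 | cyclooctatetraene (COT) | C1=C\C=C/C=C\C=C/1 | starting material
2 | cyclooctatetraene monoepoxide (meso, cis) | O1[C@@H]2/C=C\C=C/C=C\[C@H]12 | intermediate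
3 | n-octylmagnesium bromide | CCCCCCCC[Mg]Br | starting material
4 | (1S,4S,2Z,5Z,7Z)-4-octylcycloocta-2,5,7-trien-1-ol | CCCCCCCC[C@H]1/C=C\C=C/[C@H](O)/C=C\1 | intermediate
5 | triethylene glycol divinyl ether | C=COCCOCCOCCOC=C | starting material
6 | (1S,4S)-4-octylcycloocta-2,5,7-trien-1-yl vinyl ether | CCCCCCCC[C@H]1/C=C\C=C/[C@H](OC=C)/C=C\1 | intermediate
7 | 2-[(1S,8S)-8-octylcycloocta-2,4,6-trien-1-yl]acetaldehyde (trans) | CCCCCCCC[C@H]1/C=C\C=C/C=C\[C@@H]1CC=O | intermediate
8 | 2-[(1R,6S,7R,8R)-8-octylbicyclo[4.2.0]octa-2,4-dien-7-yl]acetaldehyde, cis-fused, 7,8-trans, octyl endo, CH2CHO exo (valence isomer of 9) | CCCCCCCC[C@H]1[C@H]2C=CC=C[C@H]2[C@@H]1CC=O | intermediate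
9 | 2-[(1S,6R,7R,8R)-8-octylbicyclo[4.2.0]octa-2,4-dien-7-yl]acetaldehyde, cis-fused, 7,8-trans, CH2CHO endo, octyl exo | CCCCCCCC[C@H]1[C@@H]2C=CC=C[C@@H]2[C@@H]1CC=O | intermediate
10 | triethyl 4-phosphonocrotonate, ethyl (E)-4-(diethoxyphosphoryl)but-2-enoate | CCOC(=O)/C=C/CP(=O)(OCC)OCC | starting material
11 | ethyl (2E,4E)-6-[(1S,6R,7R,8R)-8-octylbicyclo[4.2.0]octa-2,4-dien-7-yl]hexa-2,4-dienoate (bicyclic unit of 9, dienoate endo) | CCCCCCCC[C@H]1[C@@H]2C=CC=C[C@@H]2[C@@H]1C/C=C/C=C/C(=O)OCC | intermediate
12 | ethyl (2E,4E)-6-[(1R,6S,7R,8R)-8-octylbicyclo[4.2.0]octa-2,4-dien-7-yl]hexa-2,4-dienoate (bicyclic unit of 8, dienoate exo) | CCCCCCCC[C@H]1[C@H]2C=CC=C[C@H]2[C@@H]1C/C=C/C=C/C(=O)OCC | intermediate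
13 | ethyl (2E,4E)-6-[(1S,8S)-8-octylcycloocta-2,4,6-trien-1-yl]hexa-2,4-dienoate | CCCCCCCC[C@H]1/C=C\C=C/C=C\[C@@H]1C/C=C/C=C/C(=O)OCC | intermediate
14 | ethyl 1-octyl-tetracyclic 3,7-diene-6-carboxylate (IMDA adduct) | CCCCCCCC[C@H]1[C@@H]2C=C[C@@H]3[C@@H](C(=O)OCC)C=C[C@H]4C[C@H]1[C@H]2[C@@H]43 | intermediate
15 | ethyl 1-octyl-tetracyclic 3,5,7-triene-6-carboxylate | CCCCCCCC[C@H]1[C@@H]2C=CC3=C(C(=O)OCC)C=C[C@H]4C[C@H]1[C@H]2[C@@H]43 | intermediate
16 | 5,8-epidioxy (endoperoxide) ethyl ester, O–O on the convex face | CCCCCCCC[C@H]1[C@@H]2C=C[C@]3(OO5)C(C(=O)OCC)=C[C@@H]5[C@H]4C[C@H]1[C@H]2[C@@H]43 | intermediate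
17 | ethyl ester of the target (cis-5,8-dihydroxy-3,6-diene-6-carboxylate) | CCCCCCCC[C@H]1[C@@H]2C=C[C@]3(O)C(C(=O)OCC)=C[C@@H](O)[C@H]4C[C@H]1[C@H]2[C@@H]43 | intermediate
18 | CNP0106718.3 | CCCCCCCC[C@H]1[C@@H]2C=C[C@]3(O)C(C(=O)O)=C[C@@H](O)[C@H]4C[C@H]1[C@H]2[C@@H]43 | target

**Totals**
Total steps: 7. Longest linear sequence: 7 (fully linear from COT).

**Three steps most likely to fail**

Step 2 (the proposed new step): the risks are low ee, direct SN2 opening and Lewis-acid rearrangement of 2. The fallback sets out from 2 and returns at 4. Grignard 3 is transmetalated (ZnCl2, Et2O; dioxane to remove MgX2) to salt-free di-n-octylzinc F1. Epoxide 2 is then opened by the known Cu(OTf)2/BINOL-phosphoramidite desymmetrisation of COT oxide with dialkylzincs (toluene, −20 to 0 °C). This replaces the Grignard/diphosphine system by a preformed diorganozinc and a different catalyst class, and gives 4 directly.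

Step 5: the risks are slow enolisation of the inward-pointing H-6 and over-dehydrogenation (aromatisation of ring C). The fallback sets out from 14 and returns at 15. Sulfenylation of the lithium dienolate (LDA, THF, −78 °C; PhSSPh) gives the ethyl 6-(phenylsulfanyl) ester F2, with sulfur on the convex face, cis to H-5. mCPBA (1 equiv, −78 °C) gives the sulfoxide F3. Thermolysis (PhMe, 90 °C, CaCO3) causes syn-elimination toward H-5, the only syn β-hydrogen, and gives 15.

Step 6: the risk is facial selectivity, because ring B no longer folds under ring C once C5 is sp2; ene side reactions are a lesser risk. The fallback sets out from 14, bypasses 15 and returns at 17; each C–O bond is delivered by a sigmatropic shift, so no face choice on the flattened triene is needed. The dienolate of 14 (LDA, −78 °C) with PhSeCl gives the 6-(phenylselanyl) ester F4, selenium on the convex face. H2O2/pyridine gives the selenoxide F5, which rearranges [2,3] to the C8 selenenate F6 (C6=C7 now conjugated). In-situ hydrolysis gives the 8-hydroxy-6-ene ester F7. Riley oxidation (SeO2 cat., t-BuOOH, CH2Cl2, rt; ene then [2,3]) replaces the doubly allylic H-5 by OH with retention and gives 17.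

**Further compounds**
F1 | step 2 | di-n-octylzinc | CCCCCCCC[Zn]CCCCCCCC
F2 | step 5 | ethyl 6-(phenylsulfanyl) derivative of 14 (S on the convex face) | CCCCCCCC[C@H]1[C@@H]2C=C[C@@H]3[C@](Sc5ccccc5)(C(=O)OCC)C=C[C@H]4C[C@H]1[C@H]2[C@@H]43
F3 | step 5 | sulfoxide of F2 (mixture at sulfur) | CCCCCCCC[C@H]1[C@@H]2C=C[C@@H]3[C@](S(=O)c5ccccc5)(C(=O)OCC)C=C[C@H]4C[C@H]1[C@H]2[C@@H]43
F4 | step 6 | ethyl 6-(phenylselanyl) derivative of 14 (Se on the convex face) | CCCCCCCC[C@H]1[C@@H]2C=C[C@@H]3[C@]([Se]c5ccccc5)(C(=O)OCC)C=C[C@H]4C[C@H]1[C@H]2[C@@H]43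
F5 | step 6 | selenoxide of F4 | CCCCCCCC[C@H]1[C@@H]2C=C[C@@H]3[C@]([Se](=O)c5ccccc5)(C(=O)OCC)C=C[C@H]4C[C@H]1[C@H]2[C@@H]43
F6 | step 6 | C8 phenylselenenate of the 6-ene ester | CCCCCCCC[C@H]1[C@@H]2C=C[C@@H]3C(C(=O)OCC)=C[C@@H](O[Se]c5ccccc5)[C@H]4C[C@H]1[C@H]2[C@@H]43
F7 | step 6 | ethyl 8-hydroxy-3,6-diene-6-carboxylate (5-H) | CCCCCCCC[C@H]1[C@@H]2C=C[C@@H]3C(C(=O)OCC)=C[C@@H](O)[C@H]4C[C@H]1[C@H]2[C@@H]43
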